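**Retrosynthetic overview**
- Target ⇐ copper-catalysed 1,4-addition of an isopropyl Grignard to a bicyclic 4-hydroxycyclopentenone; this sets C4 last.
- Five-membered ring (formed second) ⇐ intramolecular Nozaki–Hiyama–Kishi closure of C4–C5: a (Z)-β-iodoenone becomes a β-acylvinyl chromium, so the enone β-carbon acts as donor toward the cycloheptenone carbonyl; cis fusion sets C5.
- Seven-membered ring (formed first) ⇐ ring-closing metathesis at C8=C9.
- C1–C10 ⇐ palladium-catalysed asymmetric allylic alkylation of a 2-methyl-1,3-diketone with the bis(4-methoxybenzoate) acylal of crotonaldehyde; the ester and both stereocentres arrive in one step.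
- Diketone ⇐ crossed Claisen of 5-methylhex-5-en-2-one with a silyl propiolate, then C-methylation.

Locants used below: C1 = methyl-bearing ring-fusion carbon, C2 = ring ketone, C3 = CH2, C4 = isopropyl carbon, C5 = carbinol ring-fusion carbon, C6/C7 = CH2CH2, C8 = methyl-bearing alkene carbon, C9 = alkene CH, C10 = ester carbon. In the target the C1 methyl, C5 hydroxyl and C4 isopropyl share one face; the C10 ester oxygen is on the other.

Assumption: the (R,R)-ligand is taken to give the (R) acyloxy carbon and the (R) quaternary carbon; if the sense is opposite, the (S,S)-ligand is used.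

**Step 1**
Reactants: 1 5-methylhex-5-en-2-one; 2 ethyl 3-(trimethylsilyl)prop-2-ynoate
Product: 4 4,8-dimethyl-1-(trimethylsilyl)non-8-en-1-yne-3,5-dione (racemic), via lithium diketonate 3 (not isolated)
Conditions: LiN(SiMe3)2 (2.2 equiv), THF, −78 °C; 2, −78 → 0 °C; then MeI, DMPU, 0 °C → rt
Reagents that add atoms: iodomethane, CI
Why: Kinetic deprotonation of the methyl ketone at CH3 and crossed Claisen acylation by the propiolate (the silyl group blocks conjugate addition) give the lithium 1,3-diketonate, which is C-methylated in the same flask; no lasting stereocentre is formed because C1 is still enolisable.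

**Step 2**
Reactants: 5 (E)-but-2-enal; 6 4-methoxybenzoic anhydride
Product: 7 (E)-but-2-ene-1,1-diyl bis(4-methoxybenzoate)
Conditions: FeCl3 (5 mol%), CH2Cl2, 0 °C → rt
Reagents that add atoms: none
Why: Lewis-acid-catalysed acylal formation (1,1-diacylation of an aldehyde by an anhydride) is an addition with no by-product and leaves the E alkene untouched.

**Step 3**
Reactants: 4 4,8-dimethyl-1-(trimethylsilyl)non-8-en-1-yne-3,5-dione; 7 (E)-but-2-ene-1,1-diyl bis(4-methoxybenzoate)
Product: 8 (1R,2E)-1-[(4R)-4,8-dimethyl-3,5-dioxo-1-(trimethylsilyl)non-8-en-1-yn-4-yl]but-2-en-1-yl 4-methoxybenzoate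
Conditions: NaH, THF, 0 °C; then [Pd(C3H5)Cl]2 (2.5 mol%), (R,R)-DACH-phenyl Trost ligand (7.5 mol%), 7, THF–CH2Cl2, 0 °C → rt
Reagents that add atoms: none
Why: Trost asymmetric allylic alkylation with a geminal dicarboxylate: zerovalent palladium ionises one of the two enantiotopic anisoates (sets C10), the diketone enolate attacks the acyloxy-bearing allyl terminus, and the ligand pocket has to tell the slim alkynyl ketone from the alkyl ketone to set C1, which is the less certain of the two controls (the C1 epimer is removed after step 4).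

**Step 4**
Reactants: 8 (1R,2E)-1-[(4R)-4,8-dimethyl-3,5-dioxo-1-(trimethylsilyl)non-8-en-1-yn-4-yl]but-2-en-1-yl 4-methoxybenzoate
Product: 9 (1R,7R)-3,7-dimethyl-6-oxo-7-[3-(trimethylsilyl)prop-2-ynoyl]cyclohept-2-en-1-yl 4-methoxybenzoate
Conditions: second-generation Hoveyda–Grubbs catalyst RuCl2(=CH-C6H4-2-OiPr)(H2IMes) (5 mol%), PhMe (3 mM), 80 °C
Reagents that add atoms: none
Why: Ring-closing metathesis between the propenyl group and the 1,1-disubstituted alkene gives the trisubstituted cycloheptene with loss of propene; the hindered, electron-poor silyl ynone is a poor enyne-metathesis partner, and no stereocentre changes (anisoate trans to the C1 methyl).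

**Step 5**
Reactants: 9 (1R,7R)-3,7-dimethyl-6-oxo-7-[3-(trimethylsilyl)prop-2-ynoyl]cyclohept-2-en-1-yl 4-methoxybenzoate
Product: 11 (1R,7R)-7-[(2Z)-3-iodoprop-2-enoyl]-3,7-dimethyl-6-oxocyclohept-2-en-1-yl 4-methoxybenzoate, via terminal ynone 10 (not isolated)
Conditions: AgNO3 (10 mol%), acetone–H2O, rt; then NaI, AcOH, rt
Reagents that add atoms: sodium iodide, [Na+].[I-]
Why: Silver-catalysed protodesilylation of the alkynylsilane followed by hydroiodination of the ynone (anti addition of HI) gives the (Z)-β-iodoenone with iodine cis to the acyl group, the geometry needed for ring closure.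

**Step 6**
Reactants: 11 (1R,7R)-7-[(2Z)-3-iodoprop-2-enoyl]-3,7-dimethyl-6-oxocyclohept-2-en-1-yl 4-methoxybenzoate
Product: 12 (3aS,8R,8aR)-3a-hydroxy-6,8a-dimethyl-1-oxo-1,3a,4,5,8,8a-hexahydroazulen-8-yl 4-methoxybenzoate
Conditions: CrCl2 (5 equiv), NiCl2 (5 mol%), DMF, rt
Reagents that add atoms: none
Why: Intramolecular Nozaki–Hiyama–Kishi reaction: divalent chromium with nickel catalysis turns the enone β-carbon (normally an acceptor) into a β-acylvinyl chromium donor that adds to the ring ketone (another acceptor) to close C4–C5, and the three-atom tether allows attack only on the carbonyl face syn to the acyl group, so the ring is cis-fused and the new C5 hydroxyl is cis to the C1 methyl.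

**Step 7**
Reactants: 12 (3aS,8R,8aR)-3a-hydroxy-6,8a-dimethyl-1-oxo-1,3a,4,5,8,8a-hexahydroazulen-8-yl 4-methoxybenzoate
Product: 14 (3R,3aS,8R,8aR)-3a-hydroxy-6,8a-dimethyl-1-oxo-3-(propan-2-yl)-1,2,3,3a,4,5,8,8a-octahydroazulen-8-yl 4-methoxybenzoate (CNP0246512.1), via magnesium enolate 13 (not isolated)
Conditions: i-PrMgCl (3 equiv), CuBr·SMe2 (0.3 equiv), THF, −78 → −40 °C; aq NH4Cl
Reagents that add atoms: isopropylmagnesium chloride, CC(C)[Mg]Cl
Why: Copper-catalysed conjugate addition to the cyclopentenone, in which the first equivalent of Grignard forms the C5 magnesium alkoxide and the isopropyl group is expected to arrive on the convex face of the cis-fused bicycle (the face of the alkoxide and C1 methyl, away from the folded seven-membered ring), giving C4 isopropyl cis to OH; the enolate is protonated at C3 on work-up and the ester is untouched at low temperature.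

**Compound list**
1 | 5-methylhex-5-en-2-one | CC(=O)CCC(C)=C | starting material
2 | ethyl 3-(trimethylsilyl)prop-2-ynoate | CCOC(=O)C#C[Si](C)(C)C | starting material
3 | lithium enolate of 8-methyl-1-(trimethylsilyl)non-8-en-1-yne-3,5-dione | [Li+].C=C(C)CCC(=O)/C=C(\[O-])C#C[Si](C)(C)C | intermediate
4 | 4,8-dimethyl-1-(trimethylsilyl)non-8-en-1-yne-3,5-dione (racemic) | C=C(C)CCC(=O)C(C)C(=O)C#C[Si](C)(C)C | intermediate
5 | (E)-but-2-enal | C/C=C/C=O | starting material
6 | 4-methoxybenzoic anhydride | COc1ccc(cc1)C(=O)OC(=O)c1ccc(OC)cc1 | starting material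
7 | (E)-but-2-ene-1,1-diyl bis(4-methoxybenzoate) | C/C=C/C(OC(=O)c1ccc(OC)cc1)OC(=O)c1ccc(OC)cc1 | intermediate
8 | (1R,2E)-1-[(4R)-4,8-dimethyl-3,5-dioxo-1-(trimethylsilyl)non-8-en-1-yn-4-yl]but-2-en-1-yl 4-methoxybenzoate | COc1ccc(C(=O)O[C@H](/C=C/C)[C@](C)(C(=O)CCC(C)=C)C(=O)C#C[Si](C)(C)C)cc1 | intermediate
9 | (1R,7R)-3,7-dimethyl-6-oxo-7-[3-(trimethylsilyl)prop-2-ynoyl]cyclohept-2-en-1-yl 4-methoxybenzoate | COc1ccc(C(=O)O[C@@H]2C=C(C)CCC(=O)[C@]2(C)C(=O)C#C[Si](C)(C)C)cc1 | intermediate
10 | (1R,7R)-3,7-dimethyl-6-oxo-7-(prop-2-ynoyl)cyclohept-2-en-1-yl 4-methoxybenzoate | COc1ccc(C(=O)O[C@@H]2C=C(C)CCC(=O)[C@]2(C)C(=O)C#C)cc1 | intermediate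
11 | (1R,7R)-7-[(2Z)-3-iodoprop-2-enoyl]-3,7-dimethyl-6-oxocyclohept-2-en-1-yl 4-methoxybenzoate | COc1ccc(C(=O)O[C@@H]2C=C(C)CCC(=O)[C@]2(C)C(=O)/C=C\I)cc1 | intermediate
12 | (3aS,8R,8aR)-3a-hydroxy-6,8a-dimethyl-1-oxo-1,3a,4,5,8,8a-hexahydroazulen-8-yl 4-methoxybenzoate | COc1ccc(C(=O)O[C@@H]2C=C(C)CC[C@]3(O)C=CC(=O)[C@]23C)cc1 | intermediate
13 | bis(chloromagnesium) C2-enolate C5-alkoxide of 14 | COc1ccc(C(=O)O[C@@H]2C=C(C)CC[C@]3(O[Mg]Cl)[C@@H](C(C)C)C=C(O[Mg]Cl)[C@]23C)cc1 | intermediate
14 | (3R,3aS,8R,8aR)-3a-hydroxy-6,8a-dimethyl-1-oxo-3-(propan-2-yl)-1,2,3,3a,4,5,8,8a-octahydroazulen-8-yl 4-methoxybenzoate | COc1ccc(C(=O)O[C@@H]2C=C(C)CC[C@]3(O)[C@@H](C(C)C)CC(=O)[C@]23C)cc1 | target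

**Step count**
Total steps: 7. Longest linear sequence: 6 (steps 1, 3, 4, 5, 6, 7); step 2 is a one-step side branch.

**Three steps most likely to fail, with fallbacks**

Step 3 (acylal ionisation, regiochemistry, and above all the C1 face of an acyclic diketone enolate). The fallback sets out from 4 and comes back at 9. Compound 4 is added across 1-methoxy-4-[(propa-1,2-dien-1-yloxy)methyl]benzene ([Pd(C3H5)Cl]2, Trost ligand, Et3N; hydro-alkylation of an alkoxyallene) to give (4R)-4-[(1R)-1-[(4-methoxyphenyl)methoxy]prop-2-en-1-yl]-4,8-dimethyl-1-(trimethylsilyl)non-8-en-1-yne-3,5-dione F1. Ring-closing metathesis with the same ruthenium catalyst gives (2R,3R)-3-[(4-methoxyphenyl)methoxy]-2,5-dimethyl-2-[3-(trimethylsilyl)prop-2-ynoyl]cyclohept-4-en-1-one F2. DDQ (CH2Cl2, pH 7 buffer) frees (2R,3R)-3-hydroxy-2,5-dimethyl-2-[3-(trimethylsilyl)prop-2-ynoyl]cyclohept-4-en-1-one F3, and 4-methoxybenzoyl chloride, pyridine and DMAP at 0 °C give 9. This removes the acylal ionisation and terminus question but not the C1 face question; in either series the C1 epimers are cis/trans ring diastereomers at 9 or F2 and can be separated there.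

Step 6 (the vinylchromium may be too sluggish toward a ketone flanked by a quaternary carbon, or may simply be protonated). The fallback sets out from 10, isolated after the silver-catalysed desilylation, and comes back at 14. Conjugate addition of (i-Pr)2CuLi to the ynone (THF, −78 °C; a trace of I2 to equilibrate to E) gives (1R,7R)-3,7-dimethyl-7-[(2E)-4-methylpent-2-enoyl]-6-oxocyclohept-2-en-1-yl 4-methoxybenzoate F4. Reductive cyclisation (SmI2, HMPA, t-BuOH, THF, −78 °C, or the electroreductive equivalent) then joins the β-carbon of the enone radical anion to the ring ketone and gives 14 directly. The cis ring fusion is again enforced by the tether. The C4 configuration from this closure is not predictable in advance and would have to be checked.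

Step 7 (facial selectivity at C4, or 1,2-addition and loss of the γ-alkoxide). The fallback sets out from 12 and comes back at 14. Cyclopropanation of the enone with diphenylsulfonium isopropylide (isopropyldiphenylsulfonium tetrafluoroborate, LiN(iPr)2, DME, −78 → −20 °C) gives the gem-dimethylcyclopropane (C3–C4 isopropylidene adduct of 12, cyclopropane on the face of the hydroxyl and C1 methyl) F5. Reductive opening of the cyclopropyl ketone (SmI2, HMPA, t-BuOH, THF, −78 °C) cleaves the exocyclic C3–CMe2 bond, which overlaps best with the carbonyl, and leaves isopropyl on C4 with the configuration fixed in the cyclopropanation.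

**Further compounds**
F1 | step 3 | (4R)-4-[(1R)-1-[(4-methoxyphenyl)methoxy]prop-2-en-1-yl]-4,8-dimethyl-1-(trimethylsilyl)non-8-en-1-yne-3,5-dione | COc1ccc(CO[C@H](C=C)[C@](C)(C(=O)CCC(C)=C)C(=O)C#C[Si](C)(C)C)cc1
F2 | step 3 | (2R,3R)-3-[(4-methoxyphenyl)methoxy]-2,5-dimethyl-2-[3-(trimethylsilyl)prop-2-ynoyl]cyclohept-4-en-1-one | COc1ccc(CO[C@@H]2C=C(C)CCC(=O)[C@]2(C)C(=O)C#C[Si](C)(C)C)cc1
F3 | step 3 | (2R,3R)-3-hydroxy-2,5-dimethyl-2-[3-(trimethylsilyl)prop-2-ynoyl]cyclohept-4-en-1-one | O[C@@H]1C=C(C)CCC(=O)[C@]1(C)C(=O)C#C[Si](C)(C)C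
F4 | step 6 | (1R,7R)-3,7-dimethyl-7-[(2E)-4-methylpent-2-enoyl]-6-oxocyclohept-2-en-1-yl 4-methoxybenzoate | COc1ccc(C(=O)O[C@@H]2C=C(C)CCC(=O)[C@]2(C)C(=O)/C=C/C(C)C)cc1
F5 | step 7 | C3–C4 isopropylidene (gem-dimethylcyclopropane) adduct of 12, cyclopropane cis to the C5 hydroxyl and C1 methyl | COc1ccc(C(=O)O[C@@H]2C=C(C)CC[C@]3(O)[C@H]4C(C)(C)[C@H]4C(=O)[C@]23C)cc1
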